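**Retrosynthetic overview**

1. Bisoflavolin M (7) is the O4′–C3‴ dehydrodimer of 8-chlorogenistein. Cutting the diaryl ether C–O bond gives two molecules of 5; this bond is made last by oxidative phenol C–O coupling.
2. 5 comes from genistein (4) by C8-selective electrophilic chlorination of ring A.
3. 4 comes from phloroglucinol (1), 4-hydroxyphenylacetic acid (2) and one carbon of DMF in one pot, through deoxybenzoin 3.
4. Ring order: rings A and B are bought, ring C (the pyranone) is closed in step 1, then the C–Cl bond, then the ether.

Assumption: the target has no stereocentre and no configurationally stable axis, so it is achiral and no asymmetric step is needed.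

**Route**

Step 1
Reactants: 1 phloroglucinol; 2 4-hydroxyphenylacetic acid
Product: 4 genistein, via deoxybenzoin 3 (not isolated)
Conditions: BF3·OEt2 (as solvent), 85 °C, 1.5 h; then DMF, MsCl, 70 °C, 2 h; aq. NaOAc work-up
Reagents that add atoms: N,N-dimethylformamide (DMF), CN(C)C=O
Why: Friedel–Crafts C-acylation of the symmetric triol (only one regioisomer is possible) gives the boron-chelated deoxybenzoin 3, whose active methylene is formylated by the Vilsmeier-type DMF/MsCl reagent and cyclodehydrated through an ortho hydroxyl to close ring C, a one-pot isoflavone synthesis that tolerates free phenols.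

Step 2
Reactants: 4 genistein
Product: 5 8-chlorogenistein
Conditions: NCS (1.0 equiv), DMF, 0 °C to rt, dark; recrystallisation
Reagents that add atoms: N-chlorosuccinimide (NCS), O=C1CCC(=O)N1Cl
Why: Electrophilic aromatic substitution takes the ring A carbons first, and C8 (ortho to the free 7-OH, para to the chelated 5-OH) reacts before C6, as in the recalled hypochlorite chlorination pattern of genistein (8-chloro, then 6,8-dichloro); ring B is a plain phenol and slower, and one equivalent of NCS at low temperature limits dichlorination.

Step 3
Reactants: 5 8-chlorogenistein (two molecules, one as oxygen donor and one as carbon acceptor)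
Product: 7 Bisoflavolin M, via dienone 6 (not isolated)
Conditions: Cs2CO3 (2.2 equiv), Fe(C5Me5)2 (10 mol %), n-Bu4NBF4, DMSO, carbon-felt anode, Pt cathode, undivided cell, anode held at the Fe(C5Me5)2 couple, 0.6 F/mol, Ar, 25 °C; then aq. HCl; unreacted 5 recovered
Reagents that add atoms: none
Why: Proposed new method: decamethylferrocene-mediated anodic ortho C–O dehydrodimerisation of a free 4′-hydroxyisoflavone (oxidative phenol coupling in its C–O mode). In Cs2CO3/DMSO 5 is its 7,4′-dianion, and the anode makes [Fe(C5Me5)2]+ (trivalent iron), whose mild potential allows a slightly uphill electron transfer from the ring B 4′-phenoxide only; the 7-oxide is a vinylogous carboxylate and stays untouched, so no ring A radical and no link to C6 forms. The ring B phenoxyl radicals arise in solution and not on the electrode, and they pair O4′ to C3′ because oxygen and C1′ carry most of the spin, adducts at C1′ bear no hydrogen and revert, and the unsolvated phenoxyl oxygen in DMSO is free to bond; carbonate then tautomerises dienone 6 to the aromatic ether at once. No oxygen-transfer agent is present, so no catechol or quinone forms, and the charge limit keeps the more easily oxidised product from reacting on. Closest known reaction types: peroxidase and alkaline anodic coupling of para-substituted phenols to ortho oxyphenylene links, the copper–amine synthesis of poly(phenylene oxide), and the Tl(NO3)3 coupling of 2,6-dihalophenols to diaryl ethers; a selective ortho C–O dehydrodimerisation of an unprotected hydroxyisoflavone is not known.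

**Compound list**

1 | phloroglucinol (benzene-1,3,5-triol) | Oc1cc(O)cc(O)c1 | starting material
2 | 4-hydroxyphenylacetic acid | OC(=O)Cc1ccc(O)cc1 | starting material
3 | deoxybenzoin, 2-(4-hydroxyphenyl)-1-(2,4,6-trihydroxyphenyl)ethan-1-one (not isolated) | O=C(Cc1ccc(O)cc1)c1c(O)cc(O)cc1O | intermediate
4 | genistein (5,7-dihydroxy-3-(4-hydroxyphenyl)-4H-chromen-4-one) | O=c1c(-c2ccc(O)cc2)coc2cc(O)cc(O)c12 | intermediate
5 | 8-chlorogenistein (8-chloro-5,7-dihydroxy-3-(4-hydroxyphenyl)-4H-chromen-4-one) | O=c1c(-c2ccc(O)cc2)coc2c(Cl)c(O)cc(O)c12 | intermediate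
6 | dienone, 4-(8-chloro-5,7-dihydroxy-4-oxo-4H-chromen-3-yl)-6-[4-(8-chloro-5,7-dihydroxy-4-oxo-4H-chromen-3-yl)phenoxy]cyclohexa-2,4-dien-1-one (keto tautomer of 7; racemic at the transient sp3 carbon, not isolated) | O=C1C=CC(-c2coc3c(Cl)c(O)cc(O)c3c2=O)=CC1Oc1ccc(-c2coc3c(Cl)c(O)cc(O)c3c2=O)cc1 | intermediate
7 | Bisoflavolin M (8-chloro-3-{4-[5-(8-chloro-5,7-dihydroxy-4-oxo-4H-chromen-3-yl)-2-hydroxyphenoxy]phenyl}-5,7-dihydroxy-4H-chromen-4-one; achiral) | O=c1c(-c2ccc(Oc3cc(-c4coc5c(Cl)c(O)cc(O)c5c4=O)ccc3O)cc2)coc2c(Cl)c(O)cc(O)c12 | target

**Step count and risks**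

Total steps: 3. Longest linear sequence: 3 (fully linear; bought genistein can be entered as 4).

Steps most likely to fail:

1. Step 3 (the proposed new method). The O–C against C–C preference of free ring B phenoxyl radicals is unproven. The 3′,3‴ C–C dimer and trimers are the expected by-products even in a good run, and about 20–30 % of 7 based on recovered 5 would be a good result. If the C–C dimer dominates or the anode fouls, the fallback is the known halogen-blocked oxidative ether coupling; it sets out from 5 and comes back at 7. Exhaustive bromination of 5 (NBS, 3.1 equiv, DMF, 0 °C) blocks C6 and both ortho carbons of ring B and gives 6,3′,5′-tribromo-8-chlorogenistein F1. Oxidation of F1 with Tl(NO3)3·3H2O (trivalent thallium) in MeOH–THF at −20 °C is the established ether coupling of 2,6-dibromophenols: C–C coupling is shut off and the phenol oxygen of one molecule adds to a bromine-bearing ortho carbon of the other, giving the bromodienone ether F2. Zn dust in AcOH reduces F2 with loss of that bromine to the pentabromo diaryl ether F3. Hydrogenolysis (H2, Pd/C, Et3N, EtOAc–MeOH, rt, stopped once the C–Br bonds are gone; aryl C–Cl is much slower) then gives 7.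

2. Step 2. The 6-chloro isomer, 6,8-dichlorogenistein or ring B chlorination may erode the yield, and the 6- and 8-chloro isomers may be hard to separate; the C8 assignment must be confirmed by HMBC. The fallback fixes the regiochemistry by protection; it sets out from 4 and comes back at 5. Permethylation (Me2SO4, K2CO3, acetone, reflux) gives 5,7,4′-tri-O-methylgenistein F4. With both ring A oxygens as methyl ethers, halogenation of 5,7-dimethoxychromones is known to go to C8 (a free chelated 5-OH can divert it to C6), so NCS in MeCN at rt gives 8-chloro-5,7,4′-tri-O-methylgenistein F5. BBr3 (CH2Cl2, −78 °C to rt) removes the three methyl groups and gives 5.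

3. Step 1. The one-pot may stall at the deoxybenzoin or give O-sulfonylated or tarry material with the unprotected tetraphenol. The fallback separates the two bond formations and changes both reaction types; it sets out from 1 and comes back at 4. Houben–Hoesch acylation of 1 with commercial 4-hydroxyphenylacetonitrile (ZnCl2, HCl gas, Et2O, 0 °C) precipitates 2-(4-hydroxyphenyl)-1-(2,4,6-trihydroxyphenyl)ethan-1-iminium chloride F6. Hydrolysis (water, reflux) gives deoxybenzoin 3, now isolated and recrystallised. Ring C is then closed with triethyl orthoformate in pyridine with catalytic piperidine at reflux to give 4.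

**Further compounds**

F1 | step 3 | 6,3′,5′-tribromo-8-chlorogenistein | O=c1c(-c2cc(Br)c(O)c(Br)c2)coc2c(Cl)c(O)c(Br)c(O)c12
F2 | step 3 | bromodienone ether, 2,6-dibromo-4-(6-bromo-8-chloro-5,7-dihydroxy-4-oxo-4H-chromen-3-yl)-6-[2,6-dibromo-4-(6-bromo-8-chloro-5,7-dihydroxy-4-oxo-4H-chromen-3-yl)phenoxy]cyclohexa-2,4-dien-1-one (racemic) | O=C1C(Br)=CC(-c2coc3c(Cl)c(O)c(Br)c(O)c3c2=O)=CC1(Br)Oc1c(Br)cc(-c2coc3c(Cl)c(O)c(Br)c(O)c3c2=O)cc1Br
F3 | step 3 | pentabromo diaryl ether (6,6″,3′,5′,5‴-pentabromo derivative of 7) | O=c1c(-c2cc(Br)c(Oc3cc(-c4coc5c(Cl)c(O)c(Br)c(O)c5c4=O)cc(Br)c3O)c(Br)c2)coc2c(Cl)c(O)c(Br)c(O)c12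
F4 | step 2 | 5,7,4′-tri-O-methylgenistein | COc1ccc(-c2coc3cc(OC)cc(OC)c3c2=O)cc1
F5 | step 2 | 8-chloro-5,7,4′-tri-O-methylgenistein | COc1ccc(-c2coc3c(Cl)c(OC)cc(OC)c3c2=O)cc1
F6 | step 1 | 2-(4-hydroxyphenyl)-1-(2,4,6-trihydroxyphenyl)ethan-1-iminium chloride | [NH2+]=C(Cc1ccc(O)cc1)c1c(O)cc(O)cc1O.[Cl-]
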